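**Strategy**

Ring A is not bought as a phloroglucinol but grown last on the C4a–C8a edge of a monocyclic 4-pyranone that already carries O1, C2–C4 and ring B. The resorcinol pattern of ring A (C5–OH peri to the C4 carbonyl, C7–O meta to it, C6–H and C8–H) is what a vinylketene and an alkoxyacetylene deliver, so one benzannulation of a 6-aryl-2-(diazoacetyl)-4-pyranone with ethoxyacetylene forges C8–C8a, C5–C6, C7–C8 and C4a–C5 and hands over the complete flavone. The precursor comes from 3,4-dimethoxyacetophenone by two Claisen condensations and a diazomethane acylation; dealkylation, 7,4'-dibenzylation, 3'-O-sulfation and hydrogenolysis finish.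

Key step: step 4

Assumption: the target is taken as the free hydrogen sulfate as drawn, so the last step ends with a cold, stoichiometric protonation of its potassium salt, which is the form suited to storage. Ethoxyacetylene is used as the commercial solution in hexanes. The target has no stereocentre.

**Route**

Step 1
Reactants: 1 3,4-dimethoxyacetophenone; 2 ethyl acetate
Product: 3 1-(3,4-dimethoxyphenyl)butane-1,3-dione
Conditions: NaH (2.5 equiv), EtOAc (5 equiv), THF, 0 °C to reflux; then aq. HCl
Reagents that add atoms: ethyl acetate 2, CCOC(C)=O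
Why: Crossed Claisen condensation of the aryl methyl ketone enolate with ethyl acetate, pulled to completion because the β-diketone formed is deprotonated irreversibly by NaH.

Step 2
Reactants: 3 1-(3,4-dimethoxyphenyl)butane-1,3-dione; 4 diethyl oxalate
Product: 7 6-(3,4-dimethoxyphenyl)-4-oxo-4H-pyran-2-carboxylic acid, via triketo ester 5 (not isolated), via pyranone ethyl ester 6 (not isolated)
Conditions: NaOEt (3 equiv), EtOH, 0 °C to 60 °C; then conc. HCl–AcOH (1:2), 100 °C
Reagents that add atoms: diethyl oxalate 4, CCOC(=O)C(=O)OCC; water, O
Why: Claisen acylation of the diketone at its terminal methyl group (only there does acylation end in a doubly deprotonated, fully delocalised triketo ester that drives the equilibrium), then acid-catalysed cyclodehydration of the 1,3,5-tricarbonyl unit and acid hydrolysis of the activated ester in the same pot, the sequence of the classical chelidonic acid synthesis, which can give only this pyranone and leaves aryl methyl ethers untouched.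

Step 3
Reactants: 7 6-(3,4-dimethoxyphenyl)-4-oxo-4H-pyran-2-carboxylic acid
Product: 9 2-(diazoacetyl)-6-(3,4-dimethoxyphenyl)-4H-pyran-4-one, via acid chloride 8 (not isolated)
Conditions: (COCl)2 (1.2 equiv), DMF (cat.), CH2Cl2, 0 °C to rt, evaporate; then CH2N2 (3 equiv), Et2O–THF, 0 °C
Reagents that add atoms: diazomethane, C=[N+]=[N-]
Why: Acid chloride formation under chloroiminium (Vilsmeier-type) catalysis followed by C-acylation of diazomethane, the first stage of the Arndt–Eistert sequence, with the excess diazomethane taking up the HCl so that no chloromethyl ketone forms, as is routine for the benzo-fused analogues, the chromone-2-carbonyl chlorides.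

Step 4
Reactants: 9 2-(diazoacetyl)-6-(3,4-dimethoxyphenyl)-4H-pyran-4-one; 10 ethoxyacetylene
Product: 15 7-ethoxy-5-hydroxy-3',4'-dimethoxyflavone, via pyranonylketene 11 (not isolated), via ethoxycyclobutenone 12 (not isolated), via dienylketene 13 (not isolated), via cyclohexadienone tautomer 14 (not isolated)
Conditions: 10 (3 equiv), hν (blue LED, about 440 nm), degassed ClCH2CH2Cl, rt; then 80 °C
Reagents that add atoms: ethoxyacetylene 10, C#COCC
Why: Excitation of the diazocarbonyl band expels N2, and Wolff migration of the pyranone carbon C8a to the former diazo carbon (C8) gives ketene 11, whose carbonyl carbon is the future C5; [2+2] cycloaddition with 10 forms C5–C6 and C7–C8 (12), thermal 4π ring opening cleaves C5–C8 to dienylketene 13, and 6π electrocyclisation onto the pyranone CH (C4a) followed by enolisation of 14 gives the C5 phenol. This is the second-generation Danheiser benzannulation (photochemical Wolff variant), established for α,β-unsaturated, aryl and heteroaryl diazomethyl ketones with alkoxy- and siloxyalkynes and applied here to a 4-pyranone. Ring A, the only ring closed, is completed by a thermal disrotatory 6π electrocyclisation (bond C4a–C5) after the Wolff shift and the [2+2] step have set the other three bonds; no stereocentre survives in the product. The step needs one alkyne orientation, and the polarisation of the ynol ether secures it: its nucleophilic CH carbon bonds to the electrophilic ketene carbon, so the ethoxy group ends at C7, meta to the C5 phenol. It also needs a single closure site, which is given because the only carbon neighbour of C8a in the pyranone is C4a (the other neighbour is O1), and it needs the aryl pyranone and the flavone product to stay unexcited, which light of about 440 nm should ensure because both are expected to be transparent there while the diazoketone still absorbs weakly.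

Step 5
Reactants: 15 7-ethoxy-5-hydroxy-3',4'-dimethoxyflavone
Product: 16 luteolin (5,7,3',4'-tetrahydroxyflavone)
Conditions: BBr3 (8 equiv), CH2Cl2, −78 °C to rt (40 °C if needed); then H2O, 0 °C
Reagents that add atoms: none
Why: Lewis-acid dealkylation with BBr3, in which each ether oxygen is complexed and bromide removes methyl or ethyl by SN2, cleaves the two methyl ethers and the ethyl ether alike and leaves the flavone core, which is routinely exposed to this reagent, intact.

Step 6
Reactants: 16 luteolin
Product: 17 7,4'-di-O-benzylluteolin
Conditions: BnBr (2.1 equiv), K2CO3 (2.2 equiv), DMF, 0 °C to rt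
Reagents that add atoms: benzyl bromide, BrCc1ccccc1
Why: Williamson etherification steered by phenol acidity, since carbonate in DMF ionises first the 7-hydroxyl (a vinylogous acid para to C4=O) and then the 4'-hydroxyl (conjugated through C1' with the C2=C3–C4=O unit), whereas the 3'-hydroxyl is only meta-linked and the 5-hydroxyl is locked in a hydrogen bond to C4=O, so two equivalents of benzyl bromide should go to O7 and O4', the order relied on for catechol flavonols.

Step 7
Reactants: 17 7,4'-di-O-benzylluteolin
Product: 18 potassium 7,4'-di-O-benzylluteolin 3'-sulfate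
Conditions: SO3·pyridine (4 equiv), pyridine, 50 °C; then aq. KHCO3, 0 °C
Reagents that add atoms: sulfur trioxide–pyridine complex, [O-]S(=O)(=O)[n+]1ccccc1; potassium hydrogen carbonate, [K+].OC([O-])=O
Why: Sulfation of a phenol by an SO3–amine complex, in which the 3'-hydroxyl is the only free and unchelated phenol (the 5-hydroxyl is held by the C4 carbonyl and resists these reagents), with a bicarbonate work-up that delivers the base-stable potassium aryl sulfate.

Step 8
Reactants: 18 potassium 7,4'-di-O-benzylluteolin 3'-sulfate
Product: 20 luteolin 3'-sulfate, via potassium luteolin 3'-sulfate 19 (not isolated)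
Conditions: H2 (1 atm), 10% Pd/C, MeOH–THF, rt, filter; then HCl (1.0 equiv), H2O, 0 °C, C18 desalting, freeze-dry
Reagents that add atoms: none
Why: Heterogeneous hydrogenolysis of the two benzyl ethers over palladium on carbon, to which the aryl sulfate salt and, at balloon pressure, the flavone C2=C3 bond are inert, followed by protonation with one equivalent of HCl in the cold, where the sulfate ester is hydrolysed only slowly.

**Compound list**

1 | 3,4-dimethoxyacetophenone | CC(=O)c1ccc(OC)c(OC)c1 | starting material
2 | ethyl acetate | CCOC(C)=O | starting material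
3 | 1-(3,4-dimethoxyphenyl)butane-1,3-dione | CC(=O)CC(=O)c1ccc(OC)c(OC)c1 | intermediate
4 | diethyl oxalate | CCOC(=O)C(=O)OCC | starting material
5 | ethyl 6-(3,4-dimethoxyphenyl)-2,4,6-trioxohexanoate (triketo ester, formed and consumed in step 2) | CCOC(=O)C(=O)CC(=O)CC(=O)c1ccc(OC)c(OC)c1 | intermediate
6 | ethyl 6-(3,4-dimethoxyphenyl)-4-oxo-4H-pyran-2-carboxylate (formed and consumed in step 2) | CCOC(=O)c1cc(=O)cc(-c2ccc(OC)c(OC)c2)o1 | intermediate
7 | 6-(3,4-dimethoxyphenyl)-4-oxo-4H-pyran-2-carboxylic acid | OC(=O)c1cc(=O)cc(-c2ccc(OC)c(OC)c2)o1 | intermediate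
8 | 6-(3,4-dimethoxyphenyl)-4-oxo-4H-pyran-2-carbonyl chloride (formed and consumed in step 3) | O=C(Cl)c1cc(=O)cc(-c2ccc(OC)c(OC)c2)o1 | intermediate
9 | 2-(diazoacetyl)-6-(3,4-dimethoxyphenyl)-4H-pyran-4-one | [N-]=[N+]=CC(=O)c1cc(=O)cc(-c2ccc(OC)c(OC)c2)o1 | intermediate
10 | ethoxyacetylene | C#COCC | starting material
11 | 6-(3,4-dimethoxyphenyl)-2-(2-oxoethenyl)-4H-pyran-4-one (pyranonylketene, transient in step 4) | O=C=Cc1cc(=O)cc(-c2ccc(OC)c(OC)c2)o1 | intermediate
12 | 6-(3,4-dimethoxyphenyl)-2-(2-ethoxy-4-oxocyclobut-2-en-1-yl)-4H-pyran-4-one (racemic, formed and consumed in step 4) | CCOC1=CC(=O)C1c1cc(=O)cc(-c2ccc(OC)c(OC)c2)o1 | intermediate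
13 | 6-(3,4-dimethoxyphenyl)-2-(2-ethoxy-4-oxobuta-1,3-dien-1-yl)-4H-pyran-4-one, ketenyl and pyranonyl groups cis on the C7=C8 bond (dienylketene, transient in step 4) | O=C=C/C(OCC)=C\c1cc(=O)cc(-c2ccc(OC)c(OC)c2)o1 | intermediate
14 | 2-(3,4-dimethoxyphenyl)-7-ethoxy-4aH-chromene-4,5-dione (racemic keto tautomer of 15, transient in step 4) | CCOC1=CC(=O)C2C(=O)C=C(c3ccc(OC)c(OC)c3)OC2=C1 | intermediate
15 | 7-ethoxy-5-hydroxy-3',4'-dimethoxyflavone | CCOc1cc(O)c2c(=O)cc(-c3ccc(OC)c(OC)c3)oc2c1 | intermediate
16 | luteolin (5,7,3',4'-tetrahydroxyflavone) | O=c1cc(-c2ccc(O)c(O)c2)oc2cc(O)cc(O)c12 | intermediate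
17 | 7,4'-di-O-benzylluteolin | O=c1cc(-c2ccc(OCc3ccccc3)c(O)c2)oc2cc(OCc3ccccc3)cc(O)c12 | intermediate
18 | potassium 7,4'-di-O-benzylluteolin 3'-sulfate | [K+].[O-]S(=O)(=O)Oc1cc(-c2cc(=O)c3c(O)cc(OCc4ccccc4)cc3o2)ccc1OCc1ccccc1 | intermediate
19 | potassium luteolin 3'-sulfate (formed and consumed in step 8) | [K+].[O-]S(=O)(=O)Oc1cc(-c2cc(=O)c3c(O)cc(O)cc3o2)ccc1O | intermediate
20 | luteolin 3'-sulfate | O=c1cc(-c2ccc(O)c(OS(=O)(=O)O)c2)oc2cc(O)cc(O)c12 | target

**Count and risks**

Total step count: 8. Longest linear sequence: 8 steps (1 to 20); compounds 2, 4 and 10 are commercial inputs.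

Steps most likely to fail, in order of exposure:

Step 4. The ketene may be consumed by dimerisation, or by acylating phenol already formed, before it meets the alkyne. The cyclobutenone may also open with the pyranonyl group turned outward and revert instead of closing, and residual light absorption by the pyranone may divert material. The fallback buys ring A and builds the pyranone ring instead. Setting out from 1, Claisen condensation with diethyl carbonate (NaH, THF, reflux) should give ethyl 3-(3,4-dimethoxyphenyl)-3-oxopropanoate F1. Heating this with phloroglucinol without solvent at about 240 °C (Mentzer pyrone synthesis) should give 5,7-dihydroxy-3',4'-dimethoxyflavone F2. BBr3 under the conditions of step 5 then cleaves the two methyl ethers, and the route is rejoined at luteolin 16.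

Step 6. Site control in the alkylation may be lost: benzylation of the 3'-oxygen in competition with the 4'-oxygen, or a third alkylation, would give isomeric ethers that separate poorly. The fallback protects everything and then exchanges selectively. Setting out from 16, Ac2O–pyridine should give luteolin 5,7,3',4'-tetraacetate F3. Heating with BnCl, KI and K2CO3 in acetone should exchange the acetates on the two most acidic oxygens, O7 then O4', for benzyl, because the phenoxides that leave most readily are released and alkylated first. This should give 7,4'-di-O-benzylluteolin 5,3'-diacetate F4, which can be purified by crystallisation. K2CO3 (cat.) in MeOH removes the two remaining acetates and returns the route to 17.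

Step 3. The chlorinating agent may activate the pyranone carbonyl oxygen (chloropyrylium formation), or diazomethane may add as a dipole to the acceptor-substituted pyranone double bond, both at the cost of acylation. The fallback uses diazo transfer in place of diazomethane acylation. Setting out from 3, the dianion (LiN(iPr)2, 3 equiv, THF, −78 °C) is acylated at the terminal carbon with ethyl 2,2-diethoxypropanoate to give 1-(3,4-dimethoxyphenyl)-6,6-diethoxyheptane-1,3,5-trione F5. Aqueous HCl–AcOH closes the pyranone and frees the ketone, giving 2-acetyl-6-(3,4-dimethoxyphenyl)-4H-pyran-4-one F6. LiN(SiMe3)2 followed by CF3CO2CH2CF3 at −78 °C should give 4,4,4-trifluoro-1-[6-(3,4-dimethoxyphenyl)-4-oxo-4H-pyran-2-yl]butane-1,3-dione F7, used without isolation. MsN3, Et3N and H2O in MeCN then effect detrifluoroacetylative diazo transfer and return the route to 9.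

**Further compounds**

F1 | step 4 | ethyl 3-(3,4-dimethoxyphenyl)-3-oxopropanoate | CCOC(=O)CC(=O)c1ccc(OC)c(OC)c1
F2 | step 4 | 5,7-dihydroxy-3',4'-dimethoxyflavone | COc1ccc(-c2cc(=O)c3c(O)cc(O)cc3o2)cc1OC
F3 | step 6 | luteolin 5,7,3',4'-tetraacetate | CC(=O)Oc1cc(OC(C)=O)c2c(=O)cc(-c3ccc(OC(C)=O)c(OC(C)=O)c3)oc2c1
F4 | step 6 | 7,4'-di-O-benzylluteolin 5,3'-diacetate | CC(=O)Oc1cc(-c2cc(=O)c3c(OC(C)=O)cc(OCc4ccccc4)cc3o2)ccc1OCc1ccccc1
F5 | step 3 | 1-(3,4-dimethoxyphenyl)-6,6-diethoxyheptane-1,3,5-trione | CCOC(C)(OCC)C(=O)CC(=O)CC(=O)c1ccc(OC)c(OC)c1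
F6 | step 3 | 2-acetyl-6-(3,4-dimethoxyphenyl)-4H-pyran-4-one | CC(=O)c1cc(=O)cc(-c2ccc(OC)c(OC)c2)o1
F7 | step 3 | 4,4,4-trifluoro-1-[6-(3,4-dimethoxyphenyl)-4-oxo-4H-pyran-2-yl]butane-1,3-dione | O=C(CC(=O)C(F)(F)F)c1cc(=O)cc(-c2ccc(OC)c(OC)c2)o1
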